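**Plan**

- Ring B of the target is labelled B1 (lactone oxygen), B2 (CH2OH), B3 (OH), B4 (carboxyl carbon), B5 (lactol carbon), B6 (ether oxygen). Oxygens on B1 and B3 flank B2, a carboxyl sits on B4 and the ether oxygen on B6: this is an aromatized 4-carboalkoxycyclohexane-1,3-dione with an aryloxy group α to one ketone.
- Retrosynthetic cuts, in order: the lactol C–O bond (back to the o-formyl acid), the B2–CH2OH carbon (via the aldehyde), the seven-membered lactone C(=O)–O bond, then ring B bonds B4–B5 and B1–B2. The remaining enoate is cut at its C=C bond and at the alkyl C–O bond of an alkyl aryl ether, so no diaryl ether coupling is needed.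
- Forward: ring A (from methyl orsellinate) is formylated, protected and O-alkylated by carbenoid insertion; olefination gives the α-aryloxy enoate; Michael–Claisen annulation with tert-butyl acetoacetate closes ring B, which is then dehydrogenated. The seven-membered lactone closes next and the five-membered lactol last.
- Stereochemistry: the lactol carbon is the only stereocentre. It epimerizes in solution through the open formyl acid and is fixed as (S) in the final seeded crystallization.

Key step: step 7

Remark: the lactol carbon is a hemiacetal centre that equilibrates with the open formyl acid in solution, so the (S) configuration refers to the crystalline solid; racemate 20 is assumed to crystallize as a conglomerate.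

Abbreviation: ArO = ring A aryloxy group, 3-(benzyloxy)-2-(1,3-dioxolan-2-yl)-6-(methoxycarbonyl)-5-methylphenoxy. E and Z isomers of 9 can be carried on together.

Step 1
Reactants: 1 methyl orsellinate
Product: 2 methyl haematommate (methyl 3-formyl-2,4-dihydroxy-6-methylbenzoate)
Conditions: Cl2CHOMe, TiCl4, CH2Cl2, 0 °C → rt; then aq. HCl
Reagents that add atoms: dichloromethyl methyl ether, COC(Cl)Cl; water, O
Why: Rieche formylation, an electrophilic aromatic substitution in which the titanium-bound phenol oxygens should steer the electrophile to C-3 (ortho to both), while C-5 is screened by the neighbouring methyl group; any 5-formyl isomer should be removable by crystallization.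

Step 2
Reactants: 2 methyl haematommate
Product: 3 methyl 4-(benzyloxy)-3-formyl-2-hydroxy-6-methylbenzoate
Conditions: BnBr, K2CO3, acetone, reflux
Reagents that add atoms: benzyl bromide, BrCc1ccccc1
Why: Williamson etherification; the 4-hydroxyl should react selectively because the 2-hydroxyl is hydrogen-bonded to the ester carbonyl and flanked by two substituents.

Step 3
Reactants: 3 methyl 4-(benzyloxy)-3-formyl-2-hydroxy-6-methylbenzoate
Product: 4 methyl 4-(benzyloxy)-3-(1,3-dioxolan-2-yl)-2-hydroxy-6-methylbenzoate
Conditions: HO(CH2)2OH, TsOH·H2O (cat.), benzene, reflux, Dean–Stark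
Reagents that add atoms: ethylene glycol, OCCO
Why: Acid-catalysed acetalization with azeotropic removal of water masks the aldehyde, which would otherwise be attacked by the phosphonate carbanion of step 6 (intramolecular olefination to a benzofuran) and by the acetoacetate enolate of step 7.

Step 4
Reactants: 5 triethyl phosphonoacetate
Product: 6 triethyl diazophosphonoacetate (ethyl 2-diazo-2-(diethoxyphosphoryl)acetate)
Conditions: 4-AcNHC6H4SO2N3, DBU, MeCN, 0 °C → rt
Reagents that add atoms: 4-acetamidobenzenesulfonyl azide, CC(=O)Nc1ccc(cc1)S(=O)(=O)N=[N+]=[N-]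
Why: Regitz diazo transfer from the sulfonyl azide to the doubly activated methylene group of the phosphonoacetate.

Step 5
Reactants: 4 methyl 4-(benzyloxy)-3-(1,3-dioxolan-2-yl)-2-hydroxy-6-methylbenzoate; 6 triethyl diazophosphonoacetate
Product: 7 ethyl 2-(ArO)-2-(diethoxyphosphoryl)acetate (racemic)
Conditions: Rh2(OAc)4 (2 mol%), toluene, 80 °C, slow addition of 6
Reagents that add atoms: none
Why: Rhodium-carbenoid O–H insertion alkylates the hindered, hydrogen-bonded phenol under neutral conditions and avoids base-induced condensation onto the neighbouring ester; the new stereocentre at the phosphonate carbon forms racemic and is destroyed in step 6.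

Step 6
Reactants: 7 ethyl 2-(ArO)-2-(diethoxyphosphoryl)acetate; 8 2,2-dimethoxyacetaldehyde
Product: 9 ethyl (Z)-2-(ArO)-4,4-dimethoxybut-2-enoate
Conditions: NaH, THF, 0 °C; then anhydrous 8, 0 °C → rt
Reagents that add atoms: none
Why: Horner–Wadsworth–Emmons olefination of the stabilized phosphonate anion with an unhindered aldehyde; the (Z) isomer (ester trans to the acetal carbon) is expected to predominate, and the geometry is immaterial because both alkene carbons become arene carbons.

Step 7
Reactants: 9 ethyl (Z)-2-(ArO)-4,4-dimethoxybut-2-enoate; 10 tert-butyl acetoacetate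
Product: 12 tert-butyl trans-5-(ArO)-6-(dimethoxymethyl)-2-hydroxy-4-oxocyclohex-1-ene-1-carboxylate (racemic enol form), via open-chain Michael adduct 11 (not isolated)
Conditions: KOtBu (1.2 equiv), t-BuOH/THF, rt → 60 °C; then AcOH
Reagents that add atoms: none
Why: tert-Butoxide forms the acetoacetate enolate, which adds through C-2 to the β-carbon of 9 to give 11; proton transfer then exposes the methyl-ketone enolate, whose carbon attacks the ethyl ester and expels ethoxide, and the 1,3-dione is trapped as its stable enolate, which pulls the reversible sequence forward. The closest known reaction is the Michael–Claisen annulation of acetoacetates with crotonates and cinnamates to 4-carboalkoxycyclohexane-1,3-diones. Ring B closes 6-exo-trig at the ester carbonyl. The two ring stereocentres (ether carbon and acetal-bearing carbon) are not controlled beyond equilibration toward the trans arrangement through the enolizable dione, and both disappear on aromatization. Regiochemistry follows from polarity (donor C-2 to acceptor β-carbon, γ-carbon to the enoate ester); the aryloxy group is α, not β, to a carbonyl and so is not expelled, and the ring A methyl ester (two ortho substituents) and the tert-butyl ester are too hindered to compete as Claisen acceptors.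

Step 8
Reactants: 12 tert-butyl trans-5-(ArO)-6-(dimethoxymethyl)-2-hydroxy-4-oxocyclohex-1-ene-1-carboxylate
Product: 13 tert-butyl 3-(ArO)-2-(dimethoxymethyl)-4,6-dihydroxybenzoate
Conditions: DDQ (1.1 equiv), 1,4-dioxane, rt → 60 °C
Reagents that add atoms: none
Why: Oxidative aromatization; DDQ should abstract hydride from the enolized dione and proton loss with tautomerization gives the resorcylate, a dehydrogenation known for 4-carboalkoxycyclohexane-1,3-diones, and both ring stereocentres are erased.

Step 9
Reactants: 13 tert-butyl 3-(ArO)-2-(dimethoxymethyl)-4,6-dihydroxybenzoate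
Product: 14 tert-butyl 3-(ArO)-2-(dimethoxymethyl)-5-formyl-4,6-dihydroxybenzoate
Conditions: MgCl2, Et3N, (CH2O)n, MeCN, 70 °C; then cold aq. citric acid
Reagents that add atoms: paraformaldehyde (as formaldehyde), C=O
Why: Casnati–Skattebøl ortho-formylation; the magnesium phenoxide directs formaldehyde to the only free position of ring B, which lies ortho to both hydroxyls, whereas ring A has no free phenol and should stay untouched.

Step 10
Reactants: 14 tert-butyl 3-(ArO)-2-(dimethoxymethyl)-5-formyl-4,6-dihydroxybenzoate
Product: 15 4-(benzyloxy)-2-[3-(tert-butoxycarbonyl)-2-(dimethoxymethyl)-5-formyl-4,6-dihydroxyphenoxy]-3-(1,3-dioxolan-2-yl)-6-methylbenzoic acid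
Conditions: KOH, DMSO/H2O, 80 °C, Ar; then cold aq. KHSO4 to pH 3
Reagents that add atoms: potassium hydroxide, [K+].[OH-]
Why: Saponification of a hindered methyl benzoate in aqueous DMSO; the tert-butyl ester is inert to hydroxide, the acetals and the benzyl ether are base-stable, and the ring B aldehyde is shielded from Cannizzaro reaction by its two ortho phenoxides.

Step 11
Reactants: 15 4-(benzyloxy)-2-[3-(tert-butoxycarbonyl)-2-(dimethoxymethyl)-5-formyl-4,6-dihydroxyphenoxy]-3-(1,3-dioxolan-2-yl)-6-methylbenzoic acid
Product: 16 tert-butyl 3-(benzyloxy)-6-(dimethoxymethyl)-4-(1,3-dioxolan-2-yl)-9-formyl-8-hydroxy-1-methyl-11-oxo-11H-dibenzo[b,e][1,4]dioxepine-7-carboxylate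
Conditions: DCC, DMAP (cat.), CH2Cl2 (0.005 M), rt
Reagents that add atoms: none
Why: Steglich-type carbodiimide lactonization at high dilution (7-exo-trig); only the hydroxyl ortho to the ether oxygen can reach the activated carboxyl, so the seven-membered depsidone lactone should form without protecting the hydroxyl next to the tert-butyl ester.

Step 12
Reactants: 16 tert-butyl 3-(benzyloxy)-6-(dimethoxymethyl)-4-(1,3-dioxolan-2-yl)-9-formyl-8-hydroxy-1-methyl-11-oxo-11H-dibenzo[b,e][1,4]dioxepine-7-carboxylate
Product: 17 tert-butyl 6-(dimethoxymethyl)-4-(1,3-dioxolan-2-yl)-9-formyl-3,8-dihydroxy-1-methyl-11-oxo-11H-dibenzo[b,e][1,4]dioxepine-7-carboxylate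
Conditions: H2 (1 atm), 10% Pd/C, EtOAc, rt
Reagents that add atoms: none
Why: Catalytic hydrogenolysis of the benzyl aryl ether, which under neutral conditions at one atmosphere should be much faster than reduction of the hydrogen-bonded aryl aldehyde or cleavage of the aryl acetals, provided the reaction is stopped at full debenzylation.

Step 13
Reactants: 17 tert-butyl 6-(dimethoxymethyl)-4-(1,3-dioxolan-2-yl)-9-formyl-3,8-dihydroxy-1-methyl-11-oxo-11H-dibenzo[b,e][1,4]dioxepine-7-carboxylate
Product: 18 tert-butyl 6-(dimethoxymethyl)-4-(1,3-dioxolan-2-yl)-3,8-dihydroxy-9-(hydroxymethyl)-1-methyl-11-oxo-11H-dibenzo[b,e][1,4]dioxepine-7-carboxylate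
Conditions: NaBH4, THF/i-PrOH, −20 °C; then AcOH
Reagents that add atoms: none
Why: Borohydride reduction of the only free aldehyde; the other two formyl carbons are acetals, the tert-butyl ester is inert, and the low temperature should spare the aryl ester of the lactone.

Step 14
Reactants: 18 tert-butyl 6-(dimethoxymethyl)-4-(1,3-dioxolan-2-yl)-3,8-dihydroxy-9-(hydroxymethyl)-1-methyl-11-oxo-11H-dibenzo[b,e][1,4]dioxepine-7-carboxylate
Product: 20 racemic salazinic acid (racemic lactol), via open formyl acid 19 (not isolated)
Conditions: TFA/H2O (9:1), 0 °C → rt; evaporate, triturate with H2O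
Reagents that add atoms: water, O
Why: Acidolysis of the tert-butyl ester and hydrolysis of both acetals; the freed carboxyl adds to the neighbouring formyl group (5-exo-trig ring–chain tautomerism of an o-formylbenzoic acid) to give the lactol as a racemate, since the new stereocentre cannot be controlled at this stage.

Step 15
Reactants: 20 racemic salazinic acid
Product: 21 (S)-salazinic acid (target, crystalline)
Conditions: MeCN slurry, Et3N (cat.), (S)-seed crystals, glass-bead grinding, 20 °C; filter
Reagents that add atoms: none
Why: Proposed new method: in solution the two lactol enantiomers interconvert through the achiral open formyl acid 19 (base-catalysed ring–chain tautomerism), so a seeded, ground slurry should feed all material into crystals of the (S) form if 20 is a conglomerate; the closest known reaction types are attrition-enhanced deracemization (Viedma ripening) of racemizable conglomerates and the crystallization of a single anomer from a mutarotating sugar; the (S) configuration is set here by the seed crystals (obtained once on milligram scale by chiral-phase separation and assigned by anomalous-dispersion X-ray diffraction) and persists only in the solid.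

**Compound list**

1 | methyl orsellinate | COC(=O)c1c(C)cc(O)cc1O | starting material
2 | methyl haematommate (methyl 3-formyl-2,4-dihydroxy-6-methylbenzoate) | COC(=O)c1c(C)cc(O)c(C=O)c1O | intermediate
3 | methyl 4-(benzyloxy)-3-formyl-2-hydroxy-6-methylbenzoate | COC(=O)c1c(C)cc(OCc2ccccc2)c(C=O)c1O | intermediate
4 | methyl 4-(benzyloxy)-3-(1,3-dioxolan-2-yl)-2-hydroxy-6-methylbenzoate | COC(=O)c1c(C)cc(OCc2ccccc2)c(C2OCCO2)c1O | intermediate
5 | triethyl phosphonoacetate | CCOC(=O)CP(=O)(OCC)OCC | starting material
6 | triethyl diazophosphonoacetate | CCOC(=O)C(=[N+]=[N-])P(=O)(OCC)OCC | intermediate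
7 | ethyl 2-(ArO)-2-(diethoxyphosphoryl)acetate (racemic) | CCOC(=O)C(Oc1c(C2OCCO2)c(OCc2ccccc2)cc(C)c1C(=O)OC)P(=O)(OCC)OCC | intermediate
8 | 2,2-dimethoxyacetaldehyde | COC(OC)C=O | starting material
9 | ethyl (Z)-2-(ArO)-4,4-dimethoxybut-2-enoate | CCOC(=O)/C(Oc1c(C2OCCO2)c(OCc2ccccc2)cc(C)c1C(=O)OC)=C/C(OC)OC | intermediate
10 | tert-butyl acetoacetate | CC(=O)CC(=O)OC(C)(C)C | starting material
11 | 1-tert-butyl 5-ethyl 2-acetyl-4-(ArO)-3-(dimethoxymethyl)pentanedioate (diastereomer mixture, not isolated) | CCOC(=O)C(Oc1c(C2OCCO2)c(OCc2ccccc2)cc(C)c1C(=O)OC)C(C(OC)OC)C(C(C)=O)C(=O)OC(C)(C)C | intermediate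
12 | tert-butyl trans-5-(ArO)-6-(dimethoxymethyl)-2-hydroxy-4-oxocyclohex-1-ene-1-carboxylate (racemic; one enantiomer drawn) | CC(C)(C)OC(=O)C1=C(O)CC(=O)[C@@H](Oc2c(C3OCCO3)c(OCc3ccccc3)cc(C)c2C(=O)OC)[C@@H]1C(OC)OC | intermediate
13 | tert-butyl 3-(ArO)-2-(dimethoxymethyl)-4,6-dihydroxybenzoate | CC(C)(C)OC(=O)c1c(O)cc(O)c(Oc2c(C3OCCO3)c(OCc3ccccc3)cc(C)c2C(=O)OC)c1C(OC)OC | intermediate
14 | tert-butyl 3-(ArO)-2-(dimethoxymethyl)-5-formyl-4,6-dihydroxybenzoate | CC(C)(C)OC(=O)c1c(O)c(C=O)c(O)c(Oc2c(C3OCCO3)c(OCc3ccccc3)cc(C)c2C(=O)OC)c1C(OC)OC | intermediate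
15 | 4-(benzyloxy)-2-[3-(tert-butoxycarbonyl)-2-(dimethoxymethyl)-5-formyl-4,6-dihydroxyphenoxy]-3-(1,3-dioxolan-2-yl)-6-methylbenzoic acid | CC(C)(C)OC(=O)c1c(O)c(C=O)c(O)c(Oc2c(C3OCCO3)c(OCc3ccccc3)cc(C)c2C(=O)O)c1C(OC)OC | intermediate
16 | tert-butyl 3-(benzyloxy)-6-(dimethoxymethyl)-4-(1,3-dioxolan-2-yl)-9-formyl-8-hydroxy-1-methyl-11-oxo-11H-dibenzo[b,e][1,4]dioxepine-7-carboxylate | Cc1cc(OCc3ccccc3)c(C3OCCO3)c2c1C(=O)Oc1c(C=O)c(O)c(C(=O)OC(C)(C)C)c(C(OC)OC)c1O2 | intermediate
17 | tert-butyl 6-(dimethoxymethyl)-4-(1,3-dioxolan-2-yl)-9-formyl-3,8-dihydroxy-1-methyl-11-oxo-11H-dibenzo[b,e][1,4]dioxepine-7-carboxylate | Cc1cc(O)c(C3OCCO3)c2c1C(=O)Oc1c(C=O)c(O)c(C(=O)OC(C)(C)C)c(C(OC)OC)c1O2 | intermediate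
18 | tert-butyl 6-(dimethoxymethyl)-4-(1,3-dioxolan-2-yl)-3,8-dihydroxy-9-(hydroxymethyl)-1-methyl-11-oxo-11H-dibenzo[b,e][1,4]dioxepine-7-carboxylate | Cc1cc(O)c(C3OCCO3)c2c1C(=O)Oc1c(CO)c(O)c(C(=O)OC(C)(C)C)c(C(OC)OC)c1O2 | intermediate
19 | 4,6-diformyl-3,8-dihydroxy-9-(hydroxymethyl)-1-methyl-11-oxo-11H-dibenzo[b,e][1,4]dioxepine-7-carboxylic acid (open formyl acid, not isolated) | Cc1cc(O)c(C=O)c2c1C(=O)Oc1c(CO)c(O)c(C(=O)O)c(C=O)c1O2 | intermediate
20 | racemic salazinic acid (racemic lactol) | Cc1cc(O)c(C=O)c2c1C(=O)Oc1c(CO)c(O)c3c(c1O2)C(O)OC3=O | intermediate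
21 | (S)-salazinic acid | Cc1cc(O)c(C=O)c2c1C(=O)Oc1c(CO)c(O)c3c(c1O2)[C@@H](O)OC3=O | target

**Step count**

Total: 15 steps. Longest linear sequence: 14 steps (steps 1–3 and 5–15, from methyl orsellinate 1); step 4 is a one-step side branch.

**Steps most likely to fail**

The first risk is step 15, the deracemizing crystallization. The racemate may crystallize as a racemic compound rather than a conglomerate, in which case grinding cannot amplify one hand; base-promoted solvolysis of the seven-membered lactone may also outpace deracemization. The fallback for step 15 sets out from 20 and comes back to the route at 21. Racemate 20 is separated by preparative chromatography on an immobilized amylose tris(3,5-dimethylphenylcarbamate) phase at about −20 °C, with an aprotic eluent containing a trace of acetic acid so that ring opening is slow. The (S) fraction is evaporated cold and crystallized at once; the (R) fraction is racemized with a trace of Et3N and recycled. This fallback makes no new compound (F0).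

The second risk is step 7, the Michael–Claisen annulation. The conjugate addition may stall at the hindered, donor-substituted β-carbon (retro-Michael reaction), or the transient ester enolate of 11 may close onto the ring A ester (Dieckmann reaction). The fallback for step 7 sets out from 9 and 10 and comes back to the route at 12, forming the same two ring B bonds in the reverse order. The dianion of 10 (NaH, then n-BuLi, THF, −78 °C) is acylated at its γ-carbon by the ethyl ester of 9 to give tert-butyl (Z)-6-(ArO)-8,8-dimethoxy-3,5-dioxooct-6-enoate F1. Catalytic DBU then closes ring B of F1 by intramolecular 6-endo-trig Michael addition of C-2 to the aryloxy enone; the carbocyclic dione enolate is the thermodynamic sink and is 12.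

The third risk is step 8, the DDQ aromatization. The electron-rich resorcinol product may be over-oxidized, or hydride may be abstracted at the benzylic acetal or ether C–H bonds instead of the ring. The fallback for step 8 sets out from 12 and comes back to the route at 13. Silylation (Me3SiCl, Et3N, MeCN) gives tert-butyl trans-5-(ArO)-6-(dimethoxymethyl)-2,4-bis(trimethylsilyloxy)cyclohexa-1,3-diene-1-carboxylate F2. Pd(OAc)2 in MeCN then effects a Saegusa–Ito dehydrosilylation of F2: palladation at the ester-bearing carbon of the silyl enol ether is followed by β-hydride elimination from the acetal-bearing ring carbon, and the cyclohexadienone so formed tautomerizes to the arene. Aqueous work-up removes the remaining silyl group to give 13.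

**Further compounds**

F0 | step 15 | none | none
F1 | step 7 | tert-butyl (Z)-6-(ArO)-8,8-dimethoxy-3,5-dioxooct-6-enoate | CC(C)(C)OC(=O)CC(=O)CC(=O)/C(Oc1c(C2OCCO2)c(OCc2ccccc2)cc(C)c1C(=O)OC)=C/C(OC)OC
F2 | step 8 | tert-butyl trans-5-(ArO)-6-(dimethoxymethyl)-2,4-bis(trimethylsilyloxy)cyclohexa-1,3-diene-1-carboxylate | CC(C)(C)OC(=O)C1=C(O[Si](C)(C)C)C=C(O[Si](C)(C)C)[C@@H](Oc2c(C3OCCO3)c(OCc3ccccc3)cc(C)c2C(=O)OC)[C@@H]1C(OC)OC
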